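**Retrosynthetic overview**
- The target is reached from its tris-MOM ether by acetal methanolysis. Ring C is disconnected at C3–C4 and read as the addition of a formyl C–H (the future C4) across the C2=C3 bond of an aryl 1-arylvinyl ether.
- That asymmetric 6-endo hydroacylation closes ring C, the only ring formed, and sets C2; rings A and B come from resorcinol and isovanillic acid.
- Feature the strategy rests on: in ring A, O1 sits on C8a para to the geranyl-bearing C6, and C5 and C7 carry identical oxygens. The ring A phenol is therefore mirror-symmetric about the O1–C8a···C6 axis, either carbon ortho to O1 can become C4a, and no 6- versus 8-geranyl question arises.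
- The aldehyde precursor comes from an aryl bromide (Br/Li exchange, DMF), made by Petasis methylenation of the ester of the monobrominated symmetric phenol with MOM-isovanillic acid.
- The symmetric phenol comes from resorcinol bis-MOM ether by meta C–H borylation/oxidation, silylation, lithiation/geranylation between the two MOM ethers, and desilylation.

Key step: step 11

Assumption: which antipode of the bisphosphine gives the (S) product cannot be predicted for this new substrate class; both antipodes of DTBM-SEGPHOS are commercially available, and a first run shows which one to use.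

**Step 1**
Reactants: 1 resorcinol
Product: 2 1,3-bis(methoxymethoxy)benzene
Conditions: MOMCl (2.5 equiv), i-Pr2NEt, CH2Cl2, 0 °C → rt
Reagents that add atoms: chloromethyl methyl ether, COCCl
Why: O-alkylation of both phenols with an α-chloro ether (acetal formation) is a standard, high-yielding protection.

**Step 2**
Reactants: 2 1,3-bis(methoxymethoxy)benzene
Product: 4 3,5-bis(methoxymethoxy)phenol, via arylboronic pinacol ester 3 (not isolated)
Conditions: [Ir(cod)OMe]2 (1.5 mol %), 4,4′-di-tert-butyl-2,2′-bipyridine (3 mol %), B2pin2 (1.0 equiv), THF, 80 °C; then NaOH (aq), H2O2, 0 °C → rt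
Reagents that add atoms: bis(pinacolato)diboron, CC1(C)OB(OC1(C)C)B1OC(C)(C)C(C)(C)O1 (boron of intermediate 3 only); hydrogen peroxide, OO
Why: Iridium-catalysed aromatic C–H borylation is sterically controlled and should take place only at C5, the one position of the 1,3-disubstituted arene without an ortho substituent, and alkaline peroxide oxidation of the C–B bond gives the phenol without touching the MOM ethers.

**Step 3**
Reactants: 4 3,5-bis(methoxymethoxy)phenol
Product: 5 [3,5-bis(methoxymethoxy)phenoxy]triisopropylsilane
Conditions: TIPSCl, imidazole, DMF, rt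
Reagents that add atoms: triisopropylsilyl chloride, CC(C)[Si](Cl)(C(C)C)C(C)C
Why: Silylation of the phenol gives a bulky, non-coordinating ether that survives n-BuLi and does not direct metalation.

**Step 4**
Reactants: 5 [3,5-bis(methoxymethoxy)phenoxy]triisopropylsilane; 6 geranyl bromide, (E)-1-bromo-3,7-dimethylocta-2,6-diene
Product: 8 {4-[(E)-3,7-dimethylocta-2,6-dienyl]-3,5-bis(methoxymethoxy)phenoxy}triisopropylsilane, via aryllithium 7 (not isolated)
Conditions: n-BuLi, THF, 0 °C; CuI (10 mol %), then 6, −78 °C → rt
Reagents that add atoms: n-butyllithium, CCCC[Li] (lithium of intermediate 7 only)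
Why: Directed ortho-metalation, in which both MOM ethers cooperate to deliver the base to the carbon between them while the TIPS ether shields its own neighbours, followed by copper-catalysed SN2 allylation of the hindered aryl nucleophile, which keeps the E alkene of the geranyl unit.

**Step 5**
Reactants: 8 geranylated TIPS ether
Product: 9 4-[(E)-3,7-dimethylocta-2,6-dienyl]-3,5-bis(methoxymethoxy)phenol
Conditions: TBAF, AcOH (1:1), THF, 0 °C → rt
Reagents that add atoms: none
Why: Fluoride-induced desilylation, buffered with acetic acid, frees the phenol while acetals and alkenes are inert.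

**Step 6**
Reactants: 9 4-geranyl-3,5-bis(methoxymethoxy)phenol
Product: 10 2-bromo-4-[(E)-3,7-dimethylocta-2,6-dienyl]-3,5-bis(methoxymethoxy)phenol
Conditions: NBS (1.0 equiv), CH2Cl2, −78 °C
Reagents that add atoms: N-bromosuccinimide, O=C1CCC(=O)N1Br
Why: Electrophilic aromatic bromination, in which the trioxygenated phenol ring should be far more nucleophilic than the trisubstituted alkenes, the para position is blocked by the geranyl group and the two ortho positions are equivalent, so one equivalent at low temperature should give a single monobromide.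

**Step 7**
Reactants: 11 isovanillic acid, 3-hydroxy-4-methoxybenzoic acid
Product: 13 4-methoxy-3-(methoxymethoxy)benzoic acid, via methoxymethyl ester 12 (not isolated)
Conditions: MOMCl (2.5 equiv), i-Pr2NEt, CH2Cl2, 0 °C → rt; then LiOH, THF/MeOH/H2O, rt; 1 M HCl to pH 4, 0 °C
Reagents that add atoms: chloromethyl methyl ether, COCCl
Why: Double O-alkylation of phenol and carboxylate followed by saponification of the labile methoxymethyl ester leaves the aryl MOM ether, which is stable to base and to brief mild acidification.

**Step 8**
Reactants: 10 2-bromo-4-geranyl-3,5-bis(methoxymethoxy)phenol; 13 4-methoxy-3-(methoxymethoxy)benzoic acid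
Product: 14 2-bromo-4-[(E)-3,7-dimethylocta-2,6-dienyl]-3,5-bis(methoxymethoxy)phenyl 4-methoxy-3-(methoxymethoxy)benzoate
Conditions: DIC, DMAP (cat.), CH2Cl2, 0 °C → rt
Reagents that add atoms: none
Why: Steglich esterification acylates the phenol under neutral conditions and avoids the HCl that an acid chloride preparation would bring into contact with the MOM ethers.

**Step 9**
Reactants: 14 aryl ester
Product: 15 2-bromo-4-[(E)-3,7-dimethylocta-2,6-dienyl]-3,5-bis(methoxymethoxy)phenyl 1-[4-methoxy-3-(methoxymethoxy)phenyl]vinyl ether
Conditions: Cp2TiMe2 (2.5 equiv), toluene, 70 °C, dark; filtration through basic alumina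
Reagents that add atoms: dimethyltitanocene, C[Ti](C)(C1C=CC=C1)C1C=CC=C1
Why: Petasis methylenation, in which thermally generated Cp2Ti=CH2 converts the aryl ester carbonyl into the 1-arylvinyl ether through an oxatitanacyclobutane under conditions free of Brønsted and Lewis acid that spare the MOM ethers, the aryl bromide and the hindered trisubstituted alkenes.

**Step 10**
Reactants: 15 bromo aryl vinyl ether
Product: 18 2-{1-[4-methoxy-3-(methoxymethoxy)phenyl]vinyloxy}-5-[(E)-3,7-dimethylocta-2,6-dienyl]-4,6-bis(methoxymethoxy)benzaldehyde, via aryllithium 16 (not isolated), via lithium hemiaminal alkoxide 17 (not isolated)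
Conditions: n-BuLi (1.05 equiv), THF, −78 °C, 15 min; DMF, −78 → 0 °C; H2O
Reagents that add atoms: n-butyllithium, CCCC[Li] (lithium of intermediates 16 and 17 only); N,N-dimethylformamide, CN(C)C=O
Why: Bromine–lithium exchange at −78 °C is much faster than addition of n-BuLi to the styrenyl enol ether or deprotonation on ring B, so the metal is placed only on the carbon between the enol ether oxygen and a MOM ether, and the aryllithium is then formylated with DMF (Bouveault-type formylation).

**Step 11**
Reactants: 18 aldehyde with the 1-arylvinyl ether ortho to the formyl group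
Product: 19 (S)-6-[(E)-3,7-dimethylocta-2,6-dienyl]-5,7-bis(methoxymethoxy)-2-[4-methoxy-3-(methoxymethoxy)phenyl]chroman-4-one
Conditions: [Rh(cod)Cl]2 (2.5 mol %), DTBM-SEGPHOS (5.5 mol %, antipode giving the (S) product), Na[B(3,5-(CF3)2C6H3)4] (6 mol %), degassed 1,4-dioxane, 60 °C, base-washed glassware
Reagents that add atoms: none
Why: Proposed new method: a cationic bisphosphine complex of monovalent rhodium should insert into the formyl C–H bond to give an acyl hydride of trivalent rhodium that is held by the tethered alkene and a flanking ether oxygen, which slows decarbonylation; hydride insertion into C2=C3 is expected to be reversible in both senses, but only delivery of H to C2 gives a primary alkyl–rhodium in a seven-membered rhodacycle that can reductively eliminate to form C3–C4. Delivery of H to C3 would give a tertiary, benzylic, oxygen-bearing alkyl–rhodium whose reductive elimination to a 2-aryl-2-methylbenzofuran-3-one with a quaternary carbon should be slow, so that intermediate should revert. The closest known reaction is the rhodium-catalysed endo- and enantioselective hydroacylation of ortho-allylbenzaldehydes bearing 1,1-disubstituted alkenes to 3-substituted tetralones, from which this substrate differs by having oxygen in place of the benzylic CH2. Ring C closes in a formal 6-endo-trig mode. The C2 stereocentre arises when hydride is delivered to one face of the vinyl ether and is controlled by the C2-symmetric bisphosphine, the faster-eliminating diastereomeric rhodacycle setting the enantiomer. The step needs 6-endo over 5-exo closure, face selection and chemoselectivity: the 1,1-disubstitution of the alkene secures the first, the ligand the second, and the geranyl alkenes are trisubstituted and meta to the formyl group so they cannot chelate, while acid-free conditions prevent aldol-type closure of the enol ether onto the aldehyde.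

**Step 12**
Reactants: 19 (S)-tris-MOM flavanone
Product: 20 (S)-6-geranylhesperetin, (2S)-5,7-dihydroxy-2-(3-hydroxy-4-methoxyphenyl)-6-[(2E)-3,7-dimethylocta-2,6-dienyl]chroman-4-one
Conditions: HCl (1.25 M in MeOH), 0 °C → rt; NaHCO3 (aq) work-up
Reagents that add atoms: none
Why: Acid-catalysed acetal methanolysis removes the three MOM ethers as dimethoxymethane, flavanones do not racemise under acid (that needs base-induced ring opening), and short exposure to mild acid should avoid cyclisation of the geranyl chain onto the neighbouring phenols.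

**Compound list**
1 | resorcinol | Oc1cccc(O)c1 | starting material
2 | 1,3-bis(methoxymethoxy)benzene | COCOc1cccc(OCOC)c1 | intermediate
3 | 2-[3,5-bis(methoxymethoxy)phenyl]-4,4,5,5-tetramethyl-1,3,2-dioxaborolane | COCOc1cc(OCOC)cc(B2OC(C)(C)C(C)(C)O2)c1 | intermediate
4 | 3,5-bis(methoxymethoxy)phenol | COCOc1cc(O)cc(OCOC)c1 | intermediate
5 | [3,5-bis(methoxymethoxy)phenoxy]triisopropylsilane | COCOc1cc(OCOC)cc(O[Si](C(C)C)(C(C)C)C(C)C)c1 | intermediate
6 | geranyl bromide | BrC/C=C(\C)CCC=C(C)C | starting material
7 | 2,6-bis(methoxymethoxy)-4-(triisopropylsilyloxy)phenyllithium | COCOc1cc(O[Si](C(C)C)(C(C)C)C(C)C)cc(OCOC)c1[Li] | intermediate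
8 | {4-[(E)-3,7-dimethylocta-2,6-dienyl]-3,5-bis(methoxymethoxy)phenoxy}triisopropylsilane | COCOc1cc(O[Si](C(C)C)(C(C)C)C(C)C)cc(OCOC)c1C/C=C(\C)CCC=C(C)C | intermediate
9 | 4-[(E)-3,7-dimethylocta-2,6-dienyl]-3,5-bis(methoxymethoxy)phenol | COCOc1cc(O)cc(OCOC)c1C/C=C(\C)CCC=C(C)C | intermediate
10 | 2-bromo-4-[(E)-3,7-dimethylocta-2,6-dienyl]-3,5-bis(methoxymethoxy)phenol | COCOc1cc(O)c(Br)c(OCOC)c1C/C=C(\C)CCC=C(C)C | intermediate
11 | isovanillic acid | COc1ccc(C(=O)O)cc1O | starting material
12 | methoxymethyl 4-methoxy-3-(methoxymethoxy)benzoate | COCOC(=O)c1ccc(OC)c(OCOC)c1 | intermediate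
13 | 4-methoxy-3-(methoxymethoxy)benzoic acid | COCOc1cc(C(=O)O)ccc1OC | intermediate
14 | 2-bromo-4-geranyl-3,5-bis(methoxymethoxy)phenyl 4-methoxy-3-(methoxymethoxy)benzoate | COCOc1cc(ccc1OC)C(=O)Oc1cc(OCOC)c(C/C=C(\C)CCC=C(C)C)c(OCOC)c1Br | intermediate
15 | 2-bromo-4-geranyl-3,5-bis(methoxymethoxy)phenyl 1-[4-methoxy-3-(methoxymethoxy)phenyl]vinyl ether | COCOc1cc(ccc1OC)C(=C)Oc1cc(OCOC)c(C/C=C(\C)CCC=C(C)C)c(OCOC)c1Br | intermediate
16 | aryllithium from 15 (Li in place of Br) | COCOc1cc(ccc1OC)C(=C)Oc1cc(OCOC)c(C/C=C(\C)CCC=C(C)C)c(OCOC)c1[Li] | intermediate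
17 | lithium hemiaminal alkoxide, DMF adduct of 16 | COCOc1cc(ccc1OC)C(=C)Oc1cc(OCOC)c(C/C=C(\C)CCC=C(C)C)c(OCOC)c1C(O[Li])N(C)C | intermediate
18 | 2-{1-[4-methoxy-3-(methoxymethoxy)phenyl]vinyloxy}-5-geranyl-4,6-bis(methoxymethoxy)benzaldehyde | COc1ccc(C(=C)Oc2cc(OCOC)c(C/C=C(\C)CCC=C(C)C)c(OCOC)c2C=O)cc1OCOC | intermediate
19 | (S)-6-geranyl-5,7-bis(methoxymethoxy)-2-[4-methoxy-3-(methoxymethoxy)phenyl]chroman-4-one | COc1ccc([C@@H]2CC(=O)c3c(cc(OCOC)c(C/C=C(\C)CCC=C(C)C)c3OCOC)O2)cc1OCOC | intermediate
20 | (S)-6-geranylhesperetin (CNP0264411.1) | COc1ccc([C@@H]2CC(=O)c3c(cc(O)c(C/C=C(\C)CCC=C(C)C)c3O)O2)cc1O | target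

**Step count**
Total: 12 steps. Longest linear sequence: 11 steps (steps 1–6 and 8–12 from resorcinol); step 7 is the side branch from isovanillic acid.

**Steps most likely to fail**

1. Step 11 (hydroacylation). The risks are hydride insertion and reductive elimination in the 5-exo sense, decarbonylation of the hindered 2,6-dioxygenated acyl rhodium, low face selectivity, and acid-type aldol closure of the enol ether onto the aldehyde.
Fallback by known chemistry, setting out from 9 and coming back at 20. Ortho-formylation of phenol 9 with MgCl2, Et3N and paraformaldehyde in MeCN (both ortho positions are equivalent) should give 3-geranyl-6-hydroxy-2,4-bis(methoxymethoxy)benzaldehyde F1. Addition of ethynylmagnesium bromide (THF, 0 °C) gives the racemic propargylic alcohol F2, MnO2 in CH2Cl2 the 2-hydroxyaryl ynone F3, and amine-mediated 6-endo oxa-Michael closure (Et2NH, EtOH, then AcOH) the 6-geranyl-5,7-bis(methoxymethoxy)chromone F4. Rhodium-catalysed asymmetric 1,4-addition of commercial (3-hydroxy-4-methoxyphenyl)boronic acid (COc1ccc(B(O)O)cc1O) to F4 with [Rh(OH)(cod)]2 and an electron-poor chiral biaryl bisphosphine in toluene/H2O gives the (S)-flavanone with free ring B phenol F5, and the conditions of step 12 then give 20.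

2. Step 6 (bromination). The risks are bromonium formation at the geranyl alkenes and over-bromination at the second ortho position.
Fallback setting out from 8 and coming back at 10. MOM-directed ortho-lithiation of 8 (n-BuLi, TMEDA, THF, −78 → −20 °C) at one of the two equivalent ring positions and quenching with 1,2-dibromotetrachloroethane gives the brominated TIPS ether F6 without free electrophilic bromine meeting the alkenes. Buffered desilylation as in step 5 then gives 10.

3. Step 12 (global deprotection). The risks are acid-promoted addition of the freed C5 or C7 phenol to the geranyl alkene (chroman formation) and addition of methanol to the terminal alkene.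
Fallback setting out from 19 and coming back at 20. Trans-protection with TESOTf and 2,2′-bipyridyl in CH2Cl2 at 0 °C converts the aryl MOM ethers directly into triethylsilyl ethers under buffered, non-protic conditions, giving the tris(triethylsilyl) ether F7. Buffered fluoride (TBAF/AcOH, THF, 0 °C) then frees the three phenols and gives 20.

**Further compounds**
F1 | step 11 | 3-[(E)-3,7-dimethylocta-2,6-dienyl]-6-hydroxy-2,4-bis(methoxymethoxy)benzaldehyde | COCOc1cc(O)c(C=O)c(OCOC)c1C/C=C(\C)CCC=C(C)C
F2 | step 11 | 1-[3-geranyl-6-hydroxy-2,4-bis(methoxymethoxy)phenyl]prop-2-yn-1-ol (racemic) | COCOc1cc(O)c(C(O)C#C)c(OCOC)c1C/C=C(\C)CCC=C(C)C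
F3 | step 11 | 1-[3-geranyl-6-hydroxy-2,4-bis(methoxymethoxy)phenyl]prop-2-yn-1-one | COCOc1cc(O)c(C(=O)C#C)c(OCOC)c1C/C=C(\C)CCC=C(C)C
F4 | step 11 | 6-geranyl-5,7-bis(methoxymethoxy)-4H-chromen-4-one | COCOc1cc2occc(=O)c2c(OCOC)c1C/C=C(\C)CCC=C(C)C
F5 | step 11 | (S)-6-geranyl-2-(3-hydroxy-4-methoxyphenyl)-5,7-bis(methoxymethoxy)chroman-4-one | COc1ccc([C@@H]2CC(=O)c3c(cc(OCOC)c(C/C=C(\C)CCC=C(C)C)c3OCOC)O2)cc1O
F6 | step 6 | {2-bromo-4-[(E)-3,7-dimethylocta-2,6-dienyl]-3,5-bis(methoxymethoxy)phenoxy}triisopropylsilane | COCOc1cc(O[Si](C(C)C)(C(C)C)C(C)C)c(Br)c(OCOC)c1C/C=C(\C)CCC=C(C)C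
F7 | step 12 | (S)-6-geranyl-5,7-bis(triethylsilyloxy)-2-[4-methoxy-3-(triethylsilyloxy)phenyl]chroman-4-one | COc1ccc([C@@H]2CC(=O)c3c(cc(O[Si](CC)(CC)CC)c(C/C=C(\C)CCC=C(C)C)c3O[Si](CC)(CC)CC)O2)cc1O[Si](CC)(CC)CC
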